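The data were generated by integration with made-up constants, noise included.

What share of its Sub will the summer flask have turned after 6.3 h, charged with twice the Sub and twice the Rgt of the noon flask? These are the flasks and the runs so far:

| setting | noon | autumn | dusk | midnight | summer |
|---|---|---|---|---|---|
| Sub | 80.0 mM | 32.0 mM | 80.0 mM | 80.0 mM | 160 mM |
| Rgt | 160 mM | 112 mM | 480 mM | 160 mM | 320 mM |
| Cat | 1.60 mM | 1.60 mM | 1.60 mM | 1.60 mM | 1.60 mM |
| Prd |  |  |  | 40.0 mM |  |
| time |  |  |  |  | 6.3 h |

- noon run (time / h: [Prd] / mM): 0.23: 2.7; 0.69: 10.1; 1.3: 15.6; 2.1: 23.5; 3.0: 29.3; 4.0: 37.9; 5.1: 40.4; 6.3: 45.0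
- autumn run (time / h: [Prd] / mM): 0.23: 0.4; 0.69: 5.1; 1.3: 8.0; 2.1: 9.1; 3.0: 14.2; 4.0: 17.1; 5.1: 18.2; 6.3: 20.1
- dusk run (time / h: [Prd] / mM): 0.23: 1.1; 0.69: 4.3; 1.3: 8.5; 2.1: 11.8; 3.0: 15.2; 4.0: 19.2; 5.1: 21.5; 6.3: 23.9
- midnight run (time / h: [Prd] / mM): 0.23: 43.4; 0.69: 49.1; 1.3: 54.7; 2.1: 63.3; 3.0: 69.8; 4.0: 75.1; 5.1: 81.2; 6.3: 87.0

(each reading ± 0.8 mM)

- Overall: Sub + Rgt -> Prd, with Cat as catalyst.
- Constant volume, constant temperature.
- What is held in complexes is read along with the free species.
- An order is taken over about fifteen percent of the charge, up and down.

1. the power of [Sub] that the first rate follows, about the charge of the noon run; measure it at two percent of Sub made into Prd (one fixed amount of Prd, the same in the runs compared)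
2. the power of [Rgt] that the first rate follows, about the charge of the noon run; measure it at two percent of Sub made into Prd
3. the autumn run starts with 48.0 mM less of Sub and of Rgt than the noon run, and with no Prd. Compared where both hold the same amount of Sub, once fifteen percent of what the autumn run was charged with has turned into Prd, is the autumn run faster, slower or alike (within a tenth)?
4. Prd in the summer run at 6.3 h, as a share of the Sub charged

We read the last row of the tables, run against run. Noon has made 45.0 mM of its 80.0 mM of Sub, and minus the logarithm of the share left, divided by the time, gives 0.131 /h. This is the quantity we carry, the mean constant of a run: a pseudo-first-order constant averaged over the whole curve. Midnight made 47.0 mM against those 45.0 mM, so we leave Prd out.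

Dusk gives 0.0563 /h, lower than noon, and it sits in more Rgt. Rgt falls during a run, so we replace its curve by the value at the reading nearest the middle, 3.0 h. That is 131 mM for noon and 465 mM for dusk, and between these two runs the mean constant falls as the power 0.667 of middle Rgt.

Autumn tests this replacement. Its middle Rgt of 97.8 mM predicts 0.159 /h, and its readings give 0.157 /h, with 0.0107 /h of scatter from its last reading. Autumn holds 32.0 mM of Sub against 80.0 mM, yet the line made without it fits, so we take the power of Sub as close to one, which is higher than the forecast's figure below.

For summer, one pass with the charged Rgt gives 58.5 mM of Prd. Noon had 65.1% of its final Prd at the middle reading, so summer's middle Rgt is 282 mM. The mean constant is then 0.0786 /h, and our share is 39.1%.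

The forecast says 0.85 for Sub, −0.45 for Rgt, faster for the autumn comparison and 39% for summer. Its grounds are that, with Prd harmless, “the catalyst must be dying with time”, at about 0.14 per hour.

The simulation gives 40.8% for summer, from these steps:

    Cat + Sub → Cat.Sub (195.1 /M/h)
    Cat.Sub + Rgt → Prd + Cat (3157 /M/h)
    Cat + Rgt ⇌ Cat.Rgt, settled at all times (4.560 /M)
    Cat + Rgt → G + Rgt (1.350 /M/h)

That is a mean constant of 0.0832 /h against our 0.0786 /h. The first rate follows Sub to the power 1.0 and Rgt to the power −0.41, and in the comparison at equal Sub the autumn run is faster. Used once more, the ratio of mean constants carries noon's half time of 4.76 h over to autumn as 3.97 h, and the autumn run reached half of its charge at 3.95 h.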